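## Retrosynthetic overview

1. Target 28 ⇐ 27 ⇐ 26 ⇐ 25 ⇐ 24 ⇐ 23: desilylation, acetylation, chelate-controlled reduction of an epoxy ketone, oxidation and hydroxyl-directed epoxidation lead back to the macrocyclic (Z)-allylic alcohol 23; its C13 hydroxyl first relays chirality to C11/C12 and is then corrected to 13R.
2. 23 ⇐ 22: the 14-membered carbocycle is closed by an intramolecular, ligand-controlled nickel/chromium alkenyl iodide–aldehyde coupling that forms the C12–C13 bond and the C13 carbinol in one operation.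
3. Enabling feature: C13 is a secondary carbinol carbon bonded directly to C12, the fully substituted carbon of the cis-11,12-oxirane, inside the 14-membered ring (an α,β-epoxy alcohol). Its retron is the (Z)-C11=C12(CH3)–C13H(OH) allylic alcohol, so C12 can be an alkenyl metal and C13 an aldehyde.
4. 22 ⇐ 19 ⇐ 11 + 16: the cis-fused α-methylene-γ-lactone (C1, C2) comes from a chromium-catalysed asymmetric 2-(alkoxycarbonyl)allylation/lactonisation. 11 ⇐ 5 + 9 by cross-metathesis, with C8 taken from (S)-linalool and the (Z)-iodoalkene from a Stork–Zhao olefination.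
5. Order of ring formation: γ-lactone (step 9), 14-membered carbocycle (step 11), oxirane (step 12).

Key step: step 11

Remarks
- Numbering: cembrane numbering is used for the macrocycles. C1 is the ring CH bearing C15; C2 the lactone O–CH; C3=C4(CH3); C6=C7; C8(CH3)(O); C11/C12(CH3) the oxirane; C13 the carbinol; C14 the CH2; C15(=C17H2)–C16(=O)–O–C2 the lactone.
- Assumption: (S)-(+)-linalool of high enantiomeric purity is taken as a commercial starting material.
- Assumption: in steps 9 and 11 the ligand antipode is the one that leads to Re-face addition to the aldehyde (giving 2S and 13S).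
- CIP note: with unchanged geometry, C12 is R in the free C13 alcohols 24 and 26 and S in ketone 25 and acetates 27 and 28, because the priority of C13 relative to C11 changes.

## Route

Step 1
Reactants: 1 (S)-(+)-linalool, (3S)-3,7-dimethylocta-1,6-dien-3-ol
Product: 4 (5S)-5-ethenyl-5-methyloxolan-2-ol (lactol; anomer mixture), via secondary ozonide 2 (not isolated), via hydroxy aldehyde 3 (not isolated)
Conditions: O3 (1 equiv, Sudan red indicator), CH2Cl2, −78 °C; then Me2S, −78 °C → rt
Reagents that add atoms: ozone, [O-][O+]=O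
Why: Electrophilic ozone should cleave the electron-rich trisubstituted 6,7-alkene well before the monosubstituted vinyl group (one-equivalent ozonolysis with reductive work-up), and the released hydroxy aldehyde closes to the five-membered lactol while the carbinol centre (future C8, S) is untouched.

Step 2
Reactants: 4 (5S)-5-ethenyl-5-methyloxolan-2-ol
Product: 5 (3S,6Z)-7-iodo-3-methylocta-1,6-dien-3-ol
Conditions: EtPPh3I (2.5 equiv), n-BuLi, THF, rt; I2, −78 °C; NaN(SiMe3)2, −20 °C; then 4, −78 → −20 °C
Reagents that add atoms: ethyltriphenylphosphonium iodide, CC[P+](c1ccccc1)(c1ccccc1)c1ccccc1.[I-]; iodine, II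
Why: In this Stork–Zhao olefination the excess basic ylide opens lactol 4 by ring–chain tautomerism to its hydroxy aldehyde form (the open-chain tautomer, compound 3), whose carbonyl the non-stabilised α-iodo ylide Ph3P=C(I)CH3 should attack under kinetic (cis-oxaphosphetane) control to give the (Z)-2-iodoalk-2-ene, which fixes the later cis relationship of C10 and C13 on the oxirane.

Step 3
Reactants: 6 pent-1-en-4-yne
Product: 9 (2E)-3-methylhexa-2,5-dien-1-ol, via alkenylalane 7 (not isolated), via lithium alanate 8 (not isolated)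
Conditions: AlMe3 (2 equiv), Cp2ZrCl2 (0.25 equiv), CH2Cl2, 0 °C → rt; n-BuLi, THF, −78 → 0 °C; (CH2O)n, rt; dilute HCl work-up
Reagents that add atoms: trimethylaluminium, C[Al](C)C; paraformaldehyde (formaldehyde unit), C=O
Why: Zirconocene-catalysed Negishi carboalumination should add CH3–Al syn and regioselectively across the terminal alkyne (the isolated alkene reacts far more slowly), and the derived alanate is hydroxymethylated with retention to give the (E)-trisubstituted allylic alcohol (future C2–C6 with the C4 methyl).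

Step 4
Reactants: 5 (3S,6Z)-7-iodo-3-methylocta-1,6-dien-3-ol; 9 (2E)-3-methylhexa-2,5-dien-1-ol (3 equiv)
Product: 10 (2E,5E,7S,10Z)-11-iodo-3,7-dimethyldodeca-2,5,10-triene-1,7-diol
Conditions: second-generation Hoveyda–Grubbs catalyst RuCl2(H2IMes)(=CH-C6H4-2-OiPr) (5 mol%), 1,4-benzoquinone (10 mol%), CH2Cl2, 40 °C
Reagents that add atoms: none
Why: Olefin cross-metathesis between the type-one terminal olefin 9 (in excess) and the vinyl group of the tertiary allylic alcohol 5 should favour the cross product as the (E)-alkene under thermodynamic control, while the trisubstituted alkenes and the hindered, electron-poor iodoalkene do not engage the ruthenium carbene (so ring closure within 5 is not expected) and benzoquinone suppresses migration of the skipped diene.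

Step 5
Reactants: 10 (2E,5E,7S,10Z)-11-iodo-3,7-dimethyldodeca-2,5,10-triene-1,7-diol
Product: 11 (2E,5E,7S,10Z)-7-hydroxy-11-iodo-3,7-dimethyldodeca-2,5,10-trienal
Conditions: MnO2 (excess), CH2Cl2, rt
Reagents that add atoms: none
Why: Activated MnO2 should oxidise only the primary allylic alcohol to the enal under neutral conditions, since the tertiary allylic alcohol cannot be oxidised and the skipped diene and alkenyl iodide are inert.

Step 6
Reactants: 12 3,3-diethoxypropan-1-ol
Product: 13 3,3-diethoxypropanal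
Conditions: Dess–Martin periodinane, NaHCO3, CH2Cl2, 0 °C → rt
Reagents that add atoms: none
Why: Dess–Martin oxidation converts the primary alcohol to the aldehyde under buffered, non-aqueous conditions that keep the diethyl acetal intact.

Step 7
Reactants: 13 3,3-diethoxypropanal; 14 ethyl acrylate
Product: 15 ethyl 5,5-diethoxy-3-hydroxy-2-methylidenepentanoate (racemic)
Conditions: DABCO (1 equiv), 1,4-dioxane/H2O (1:1), rt
Reagents that add atoms: none
Why: In this Morita–Baylis–Hillman reaction DABCO adds to the acrylate and the resulting enolate adds to the unhindered aliphatic aldehyde; the new carbinol centre is racemic and is erased in step 8.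

Step 8
Reactants: 15 ethyl 5,5-diethoxy-3-hydroxy-2-methylidenepentanoate
Product: 16 ethyl (2Z)-2-(bromomethyl)-5,5-diethoxypent-2-enoate
Conditions: NBS, Me2S, CH2Cl2, 0 °C → rt
Reagents that add atoms: N-bromosuccinimide, O=C1CCC(=O)N1Br
Why: The bromodimethylsulfonium reagent formed from NBS and Me2S activates the allylic hydroxyl and bromide attacks in the SN2' sense, which should give the thermodynamically preferred (Z)-2-(bromomethyl)alk-2-enoate without acid that would endanger the acetal.

Step 9
Reactants: 11 (2E,5E,7S,10Z)-7-hydroxy-11-iodo-3,7-dimethyldodeca-2,5,10-trienal; 16 ethyl (2Z)-2-(bromomethyl)-5,5-diethoxypent-2-enoate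
Product: 19 (4S,5S)-4-(2,2-diethoxyethyl)-5-[(1E,4E,6S,9Z)-6-hydroxy-10-iodo-2,6-dimethylundeca-1,4,9-trien-1-yl]-3-methylideneoxolan-2-one, via silyl ether ester 17 (not isolated), via hydroxy ester 18 (not isolated)
Conditions: CrCl2 (10 mol%), chiral tridentate 1,8-bis(4-alkyl-oxazolin-2-yl)carbazole ligand (12 mol%), Mn powder, Me3SiCl, iPr2NEt (cat.), THF, rt; then PPTS, EtOH, rt
Reagents that add atoms: none
Why: In this catalytic asymmetric Nozaki–Hiyama-type 2-(alkoxycarbonyl)allylation the γ-substituted allyl species on trivalent chromium should add to the enal carbonyl by γ-attack through a chair transition state to give the syn adduct (hence the cis lactone after acid-induced desilylation and lactonisation), while the chiral ligand on chromium selects the Re face so that C2 and C1 are both S (catalyst control, the remote C8 centre having no influence) and the iodoalkene stays inert in the absence of nickel.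

Step 10
Reactants: 19 (4S,5S)-4-(2,2-diethoxyethyl)-5-[(1E,4E,6S,9Z)-6-hydroxy-10-iodo-2,6-dimethylundeca-1,4,9-trien-1-yl]-3-methylideneoxolan-2-one
Product: 22 2-[(2S,3S)-2-[(1E,4E,6S,9Z)-10-iodo-2,6-dimethyl-6-(triethylsilyloxy)undeca-1,4,9-trien-1-yl]-4-methylidene-5-oxooxolan-3-yl]acetaldehyde, via silyl ether acetal 20 (not isolated), via pyridinium salt 21 (not isolated)
Conditions: Et3SiOTf (3.5 equiv), 2,6-lutidine (5 equiv), CH2Cl2, −40 → 0 °C; then H2O, rt
Reagents that add atoms: triethylsilyl trifluoromethanesulfonate, CC[Si](CC)(CC)OS(=O)(=O)C(F)(F)F; water, O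
Why: The silyl triflate/hindered pyridine pair should first silylate the tertiary alcohol and then ionise the diethyl acetal to an oxocarbenium ion that is trapped by 2,6-lutidine as a pyridinium salt and hydrolysed to the aldehyde on addition of water (silyl-triflate-mediated acetal cleavage), so that the C8 oxygen is protected and C13 unmasked in one non-acidic operation.

Step 11
Reactants: 22 2-[(2S,3S)-2-[(1E,4E,6S,9Z)-10-iodo-2,6-dimethyl-6-(triethylsilyloxy)undeca-1,4,9-trien-1-yl]-4-methylidene-5-oxooxolan-3-yl]acetaldehyde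
Product: 23 (1S,2S,3E,6E,8S,11Z,13S)-13-hydroxy-8-(triethylsilyloxy)cembra-3,6,11,15(17)-tetraen-16,2-olide
Conditions: CrCl2 (8 equiv), NiCl2 (0.2 equiv), chiral N-[2-(4-isopropyl-4,5-dihydrooxazol-2-yl)phenyl]methanesulfonamide ligand (9 equiv), Et3N (9 equiv), THF, rt, syringe-pump addition of 22 (final 2 mM)
Reagents that add atoms: none
Why: Zerovalent nickel (generated in situ from NiCl2 by divalent chromium) inserts into the C12–I bond with retention, the alkenyl group is transferred to trivalent chromium, and this alkenylchromium adds 1,2 to the tethered C13 aldehyde; the closest known reaction type is the Nozaki–Hiyama–Kishi macrocyclisation of alkenyl iodides onto aldehydes in its ligand-controlled asymmetric form. The only ring closed is the 14-membered carbocycle, by a 14-exo-trig addition to the carbonyl carbon. The single new stereocentre, C13, is controlled by the chiral oxazoline–sulfonamide ligand on chromium (antipode chosen for Re-face addition, 13S), the resident C1 centre being β to the aldehyde and only a weak director. The step needs retention of the (Z)-C11=C12 geometry, which the configurationally stable trisubstituted alkenyl–nickel and alkenyl–chromium intermediates secure, and chemoselectivity for the aldehyde over the lactone carbonyl and the methylene-lactone acceptor, which the low basicity and high oxophilicity of alkenylchromium reagents secure. Ring closure over oligomerisation is favoured by slow addition at high dilution and by the restricted chain (cis-fused lactone, two (E)-alkenes, the (Z)-alkenyl terminus, quaternary C8), and the silyl ether keeps the C8 oxygen off chromium. One operation should thus deliver the ring, the C12–C13 bond, the in-ring (Z)-olefin and the C13 hydroxyl that later steers the oxirane and becomes the acetate site.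

Step 12
Reactants: 23 (1S,2S,3E,6E,8S,11Z,13S)-13-hydroxy-8-(triethylsilyloxy)cembra-3,6,11,15(17)-tetraen-16,2-olide
Product: 24 (1S,2S,3E,6E,8S,11S,12R,13S)-11,12-epoxy-13-hydroxy-8-(triethylsilyloxy)cembra-3,6,15(17)-trien-16,2-olide
Conditions: m-CPBA (1.1 equiv), NaHCO3, CH2Cl2, −20 → 0 °C
Reagents that add atoms: 3-chloroperoxybenzoic acid, O=C(OO)c1cccc(Cl)c1
Why: In this hydroxyl-directed peracid epoxidation, hydrogen bonding to the (13S) hydroxyl should deliver oxygen to the electron-rich (Z)-trisubstituted C11=C12 bond syn to the OH in the conformer that places H13 in the alkene plane facing C10 (1,3-allylic strain, threo selectivity, also the outer face of the ring), setting C11 and C12 as in the target, while the C3=C4 bond (deactivated by the allylic lactone oxygen), the disubstituted C6=C7 bond and the electron-poor methylene lactone react more slowly.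

Step 13
Reactants: 24 (1S,2S,3E,6E,8S,11S,12R,13S)-11,12-epoxy-13-hydroxy-8-(triethylsilyloxy)cembra-3,6,15(17)-trien-16,2-olide
Product: 25 (1S,2S,3E,6E,8S,11S,12S)-11,12-epoxy-13-oxo-8-(triethylsilyloxy)cembra-3,6,15(17)-trien-16,2-olide
Conditions: Dess–Martin periodinane, NaHCO3, CH2Cl2, 0 °C → rt
Reagents that add atoms: none
Why: Buffered Dess–Martin oxidation of the only free hydroxyl gives the α,β-epoxy ketone without epimerisable centres at risk, because C12 is quaternary and C1 is β to the new carbonyl.

Step 14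
Reactants: 25 (1S,2S,3E,6E,8S,11S,12S)-11,12-epoxy-13-oxo-8-(triethylsilyloxy)cembra-3,6,15(17)-trien-16,2-olide
Product: 26 (1S,2S,3E,6E,8S,11S,12R,13R)-11,12-epoxy-13-hydroxy-8-(triethylsilyloxy)cembra-3,6,15(17)-trien-16,2-olide
Conditions: Zn(BH4)2, Et2O, −30 °C
Reagents that add atoms: none
Why: In this chelation-controlled reduction Zn(BH4)2 should bridge the ketone and oxirane oxygens and deliver hydride to C13 from the face of the C12 methyl, opposite the oxirane carbon C11 (erythro-selective reduction of α,β-epoxy ketones), giving the (13R) carbinol while the lactone and its exocyclic alkene are not reduced by this mild reagent at low temperature.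

Step 15
Reactants: 26 (1S,2S,3E,6E,8S,11S,12R,13R)-11,12-epoxy-13-hydroxy-8-(triethylsilyloxy)cembra-3,6,15(17)-trien-16,2-olide
Product: 27 (1S,2S,3E,6E,8S,11S,12S,13R)-13-acetoxy-11,12-epoxy-8-(triethylsilyloxy)cembra-3,6,15(17)-trien-16,2-olide
Conditions: Ac2O, DMAP (cat.), pyridine, CH2Cl2, 0 °C → rt
Reagents that add atoms: acetic anhydride, CC(=O)OC(C)=O
Why: DMAP-catalysed acylation esterifies the only free (secondary) hydroxyl under weakly basic conditions that do not trigger epoxide migration, the tertiary C8 oxygen being silylated.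

Step 16
Reactants: 27 (1S,2S,3E,6E,8S,11S,12S,13R)-13-acetoxy-11,12-epoxy-8-(triethylsilyloxy)cembra-3,6,15(17)-trien-16,2-olide
Product: 28 (1S,2S,3E,6E,8S,11S,12S,13R)-13-acetoxy-11,12-epoxy-8-hydroxycembra-3,6,15(17)-trien-16,2-olide (target)
Conditions: HF·pyridine, pyridine, THF, 0 °C → rt
Reagents that add atoms: none
Why: Pyridine-buffered fluoride should cleave the tertiary triethylsilyl ether through formation of the strong Si–F bond without opening the acetate-deactivated oxirane or touching the acetate and the α-methylene lactone.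

## Compound list

1 | (S)-(+)-linalool, (3S)-3,7-dimethylocta-1,6-dien-3-ol | C=C[C@@](C)(O)CCC=C(C)C | starting material
2 | 3-[(3S)-3-hydroxy-3-methylpent-4-en-1-yl]-5,5-dimethyl-1,2,4-trioxolane (secondary ozonide) | C=C[C@@](C)(O)CCC1OOC(C)(C)O1 | intermediate (not isolated)
3 | (4S)-4-hydroxy-4-methylhex-5-enal | C=C[C@@](C)(O)CCC=O | intermediate (not isolated)
4 | (5S)-5-ethenyl-5-methyloxolan-2-ol | C=C[C@]1(C)CCC(O)O1 | intermediate
5 | (3S,6Z)-7-iodo-3-methylocta-1,6-dien-3-ol | C=C[C@@](C)(O)CC/C=C(/C)I | intermediate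
6 | pent-1-en-4-yne | C=CCC#C | starting material
7 | dimethyl[(1E)-2-methylpenta-1,4-dien-1-yl]alumane | C=CC/C(C)=C/[Al](C)C | intermediate (not isolated)
8 | lithium butyl(dimethyl)[(1E)-2-methylpenta-1,4-dien-1-yl]aluminate | [Li+].C=CC/C(C)=C/[Al-](C)(C)CCCC | intermediate (not isolated)
9 | (2E)-3-methylhexa-2,5-dien-1-ol | C=CC/C(C)=C/CO | intermediate
10 | (2E,5E,7S,10Z)-11-iodo-3,7-dimethyldodeca-2,5,10-triene-1,7-diol | OC/C=C(\C)C/C=C/[C@@](C)(O)CC/C=C(/C)I | intermediate
11 | (2E,5E,7S,10Z)-7-hydroxy-11-iodo-3,7-dimethyldodeca-2,5,10-trienal | O=C/C=C(\C)C/C=C/[C@@](C)(O)CC/C=C(/C)I | intermediate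
12 | 3,3-diethoxypropan-1-ol | CCOC(CCO)OCC | starting material
13 | 3,3-diethoxypropanal | CCOC(CC=O)OCC | intermediate
14 | ethyl acrylate | C=CC(=O)OCC | starting material
15 | ethyl 5,5-diethoxy-3-hydroxy-2-methylidenepentanoate (racemic) | C=C(C(=O)OCC)C(O)CC(OCC)OCC | intermediate
16 | ethyl (2Z)-2-(bromomethyl)-5,5-diethoxypent-2-enoate | CCOC(=O)/C(CBr)=C/CC(OCC)OCC | intermediate
17 | ethyl (3S,4S,5E,8E,10S,13Z)-3-(2,2-diethoxyethyl)-10-hydroxy-14-iodo-6,10-dimethyl-2-methylidene-4-(trimethylsilyloxy)pentadeca-5,8,13-trienoate | C=C(C(=O)OCC)[C@H](CC(OCC)OCC)[C@@H](O[Si](C)(C)C)/C=C(\C)C/C=C/[C@@](C)(O)CC/C=C(/C)I | intermediate (not isolated)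
18 | ethyl (3S,4S,5E,8E,10S,13Z)-3-(2,2-diethoxyethyl)-4,10-dihydroxy-14-iodo-6,10-dimethyl-2-methylidenepentadeca-5,8,13-trienoate | C=C(C(=O)OCC)[C@H](CC(OCC)OCC)[C@@H](O)/C=C(\C)C/C=C/[C@@](C)(O)CC/C=C(/C)I | intermediate (not isolated)
19 | (4S,5S)-4-(2,2-diethoxyethyl)-5-[(1E,4E,6S,9Z)-6-hydroxy-10-iodo-2,6-dimethylundeca-1,4,9-trien-1-yl]-3-methylideneoxolan-2-one | C=C1C(=O)O[C@@H](/C=C(\C)C/C=C/[C@@](C)(O)CC/C=C(/C)I)[C@H]1CC(OCC)OCC | intermediate
20 | (4S,5S)-4-(2,2-diethoxyethyl)-5-[(1E,4E,6S,9Z)-10-iodo-2,6-dimethyl-6-(triethylsilyloxy)undeca-1,4,9-trien-1-yl]-3-methylideneoxolan-2-one | C=C1C(=O)O[C@@H](/C=C(\C)C/C=C/[C@@](C)(O[Si](CC)(CC)CC)CC/C=C(/C)I)[C@H]1CC(OCC)OCC | intermediate (not isolated)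
21 | 1-{1-ethoxy-2-[(2S,3S)-2-[(1E,4E,6S,9Z)-10-iodo-2,6-dimethyl-6-(triethylsilyloxy)undeca-1,4,9-trien-1-yl]-4-methylidene-5-oxooxolan-3-yl]ethyl}-2,6-dimethylpyridinium trifluoromethanesulfonate | C=C1C(=O)O[C@@H](/C=C(\C)C/C=C/[C@@](C)(O[Si](CC)(CC)CC)CC/C=C(/C)I)[C@H]1CC(OCC)[n+]1c(C)cccc1C.[O-]S(=O)(=O)C(F)(F)F | intermediate (not isolated)
22 | 2-[(2S,3S)-2-[(1E,4E,6S,9Z)-10-iodo-2,6-dimethyl-6-(triethylsilyloxy)undeca-1,4,9-trien-1-yl]-4-methylidene-5-oxooxolan-3-yl]acetaldehyde | C=C1C(=O)O[C@@H](/C=C(\C)C/C=C/[C@@](C)(O[Si](CC)(CC)CC)CC/C=C(/C)I)[C@H]1CC=O | intermediate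
23 | (1S,2S,3E,6E,8S,11Z,13S)-13-hydroxy-8-(triethylsilyloxy)cembra-3,6,11,15(17)-tetraen-16,2-olide | C=C1C(=O)O[C@H]2/C=C(\C)C/C=C/[C@@](C)(O[Si](CC)(CC)CC)CC/C=C(/C)[C@@H](O)C[C@@H]12 | intermediate
24 | (1S,2S,3E,6E,8S,11S,12R,13S)-11,12-epoxy-13-hydroxy-8-(triethylsilyloxy)cembra-3,6,15(17)-trien-16,2-olide | C=C1C(=O)O[C@H]2/C=C(\C)C/C=C/[C@@](C)(O[Si](CC)(CC)CC)CC[C@@H]3O[C@]3(C)[C@@H](O)C[C@@H]12 | intermediate
25 | (1S,2S,3E,6E,8S,11S,12S)-11,12-epoxy-13-oxo-8-(triethylsilyloxy)cembra-3,6,15(17)-trien-16,2-olide | C=C1C(=O)O[C@H]2/C=C(\C)C/C=C/[C@@](C)(O[Si](CC)(CC)CC)CC[C@@H]3O[C@]3(C)C(=O)C[C@@H]12 | intermediate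
26 | (1S,2S,3E,6E,8S,11S,12R,13R)-11,12-epoxy-13-hydroxy-8-(triethylsilyloxy)cembra-3,6,15(17)-trien-16,2-olide | C=C1C(=O)O[C@H]2/C=C(\C)C/C=C/[C@@](C)(O[Si](CC)(CC)CC)CC[C@@H]3O[C@]3(C)[C@H](O)C[C@@H]12 | intermediate
27 | (1S,2S,3E,6E,8S,11S,12S,13R)-13-acetoxy-11,12-epoxy-8-(triethylsilyloxy)cembra-3,6,15(17)-trien-16,2-olide | C=C1C(=O)O[C@H]2/C=C(\C)C/C=C/[C@@](C)(O[Si](CC)(CC)CC)CC[C@@H]3O[C@]3(C)[C@H](OC(C)=O)C[C@@H]12 | intermediate
28 | (1S,2S,3E,6E,8S,11S,12S,13R)-13-acetoxy-11,12-epoxy-8-hydroxycembra-3,6,15(17)-trien-16,2-olide | C=C1C(=O)O[C@H]2/C=C(\C)C/C=C/[C@@](C)(O)CC[C@@H]3O[C@]3(C)[C@H](OC(C)=O)C[C@@H]12 | target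

## Step count and risks

Total step count: 16. Longest linear sequence: 12 steps (steps 1, 2, 4, 5, 9, 10, 11, 12, 13, 14, 15, 16).

Step 11 (ring closure). The ligand on chromium may discriminate the two faces of the C13 aldehyde poorly within the macrocyclic transition state, and oligomerisation may compete. The fallback sets out from 22. The ring is closed without chiral ligand (CrCl2, NiCl2 cat., DMSO/THF, high dilution), which should give 23 together with its C13 epimer, (1S,2S,3E,6E,8S,11Z,13R)-13-hydroxy-8-(triethylsilyloxy)cembra-3,6,11,15(17)-tetraen-16,2-olide F1. The mixture is oxidised with Dess–Martin periodinane to the single macrocyclic enone (1S,2S,3E,6E,8S,11Z)-13-oxo-8-(triethylsilyloxy)cembra-3,6,11,15(17)-tetraen-16,2-olide F2. F2 is then reduced with catecholborane and the (R)-configured Corey–Bakshi–Shibata oxazaborolidine (alkenyl group large, C14 methylene small), which sets 13S by reagent control and comes back to the route at 23.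

Step 9 (asymmetric allylation/lactonisation). Catalyst control over the aldehyde face may be eroded on the large enal 11, whose free tertiary hydroxyl can bind chromium, which would give both cis lactones relative to C8. The fallback sets out from 9 and changes the order of fragment union. Oxidation of 9 with MnO2 gives (2E)-3-methylhexa-2,5-dienal F3. The same chromium-catalysed asymmetric allylation with 16 (CrCl2 cat., the carbazole bis(oxazoline) ligand, Mn powder, Me3SiCl, THF) is run on this small, hydroxyl-free aldehyde and should give the silyl ether ethyl (3S,4S,5E)-3-(2,2-diethoxyethyl)-6-methyl-2-methylidene-4-(trimethylsilyloxy)nona-5,8-dienoate F4. PPTS in EtOH should free the hydroxy ester ethyl (3S,4S,5E)-3-(2,2-diethoxyethyl)-4-hydroxy-6-methyl-2-methylidenenona-5,8-dienoate F5, which lactonises to (4S,5S)-4-(2,2-diethoxyethyl)-3-methylidene-5-[(1E)-2-methylpenta-1,4-dien-1-yl]oxolan-2-one F6. Cross-metathesis of F6 with 5 (second-generation Hoveyda–Grubbs catalyst RuCl2(H2IMes)(=CH-C6H4-2-OiPr); the hindered 1,1-disubstituted methylene lactone is a poor metathesis partner) comes back to the route at 19.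

Step 14 (reduction of the epoxy ketone). Chelation control may be lost in the macrocycle, so that hydride attacks the other carbonyl face and returns the threo alcohol, or conjugate reduction of the methylene lactone may intrude. The fallback sets out from 24 and avoids the redox pair. A Mitsunobu reaction with acetic acid (PPh3, diisopropyl azodicarboxylate, toluene, 0 °C → rt) displaces the activated C13 oxygen with inversion and gives the acetate directly, coming back to the route at 27; it makes no new compound (entry F0).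

Further compounds
F1 | step 11 | (1S,2S,3E,6E,8S,11Z,13R)-13-hydroxy-8-(triethylsilyloxy)cembra-3,6,11,15(17)-tetraen-16,2-olide | C=C1C(=O)O[C@H]2/C=C(\C)C/C=C/[C@@](C)(O[Si](CC)(CC)CC)CC/C=C(/C)[C@H](O)C[C@@H]12
F2 | step 11 | (1S,2S,3E,6E,8S,11Z)-13-oxo-8-(triethylsilyloxy)cembra-3,6,11,15(17)-tetraen-16,2-olide | C=C1C(=O)O[C@H]2/C=C(\C)C/C=C/[C@@](C)(O[Si](CC)(CC)CC)CC/C=C(/C)C(=O)C[C@@H]12
F3 | step 9 | (2E)-3-methylhexa-2,5-dienal | C=CC/C(C)=C/C=O
F4 | step 9 | ethyl (3S,4S,5E)-3-(2,2-diethoxyethyl)-6-methyl-2-methylidene-4-(trimethylsilyloxy)nona-5,8-dienoate | C=C(C(=O)OCC)[C@H](CC(OCC)OCC)[C@@H](O[Si](C)(C)C)/C=C(\C)CC=C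
F5 | step 9 | ethyl (3S,4S,5E)-3-(2,2-diethoxyethyl)-4-hydroxy-6-methyl-2-methylidenenona-5,8-dienoate | C=C(C(=O)OCC)[C@H](CC(OCC)OCC)[C@@H](O)/C=C(\C)CC=C
F6 | step 9 | (4S,5S)-4-(2,2-diethoxyethyl)-3-methylidene-5-[(1E)-2-methylpenta-1,4-dien-1-yl]oxolan-2-one | C=C1C(=O)O[C@@H](/C=C(\C)CC=C)[C@H]1CC(OCC)OCC
F0 | step 14 | none | none
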